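The decalin is disconnected at C4–C5, C9–C10 and C8–O, which unfolds rings A and B into a linear (E,E)-farnesylacetone chain. The feature exploited is that C4, C5, C10, C9 and the carbinol carbon C8 lie head-to-tail on that chain, with the C13 carbonyl oxygen a six-membered-ring reach from C8. One Lewis-acid cascade, started at an enantiopure C3–C4 oxirane that already carries the C18 silyloxymethyl group, closes ring A, ring B and a temporary dihydropyran and sets C4, C5, C10, C9 and C8. The precursor is thus a silyl-protected epoxy-farnesylacetone. Afterwards C3 is deoxygenated, the ketone unmasked, and C14–C15, C13 and the malonate are added.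

Key step: step 4

Assumption: "labdane" is used only for the carbon skeleton and its locants (C13 carbonyl carbon, C16 its methyl, C17 on C8, C18 the equatorial CH2O and C19 the axial CH3 on C4, C20 on C10), configurations are always given explicitly (ent series), and (5E,9E)-farnesylacetone is taken as purchasable as the single geometric isomer.

Step 1
Reactants: 1 (5E,9E)-farnesylacetone [(5E,9E)-6,10,14-trimethylpentadeca-5,9,13-trien-2-one]
Product: 2 (5E,9E,13E)-15-hydroxy-6,10,14-trimethylpentadeca-5,9,13-trien-2-one
Conditions: SeO2 (0.3 equiv), salicylic acid (0.1 equiv), tBuOOH (3 equiv), CH2Cl2, 0 °C to rt, stopped at partial conversion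
Reagents that add atoms: selenium dioxide, O=[Se]=O (oxygen carrier); tert-butyl hydroperoxide, CC(C)(C)OO (terminal oxidant)
Why: Riley-type allylic oxidation: SeO2 attacks the terminal, most accessible gem-dimethyl alkene in an ene reaction and the [2,3]-sigmatropic shift that follows places oxygen on the methyl group trans to the chain, so only the (13E)-alcohol should form, while the methyl ketone is not attacked at room temperature and unreacted 1 is recovered.

Step 2
Reactants: 2 (5E,9E,13E)-15-hydroxy-6,10,14-trimethylpentadeca-5,9,13-trien-2-one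
Product: 3 (5E,9E)-12-[(2R,3R)-3-(hydroxymethyl)-3-methyloxiran-2-yl]-6,10-dimethyldodeca-5,9-dien-2-one
Conditions: Ti(OiPr)4 (0.1 equiv), D-(−)-diethyl tartrate (0.12 equiv), tBuOOH (2 equiv, in decane), 4 Å molecular sieves, CH2Cl2, −20 °C
Reagents that add atoms: tert-butyl hydroperoxide, CC(C)(C)OO
Why: Sharpless asymmetric epoxidation: only the alkene next to the titanium-bound allylic hydroxyl is oxidised, and the D-(−)-tartrate ligand directs the peroxide oxygen to the face that gives the (2R,3R)-oxirane (labdane 3R,4R), the configuration that leads to the ent decalin series required.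

Step 3
Reactants: 3 (5E,9E)-12-[(2R,3R)-3-(hydroxymethyl)-3-methyloxiran-2-yl]-6,10-dimethyldodeca-5,9-dien-2-one
Product: 4 (5E,9E)-12-[(2R,3R)-3-({[tert-butyl(diphenyl)silyl]oxy}methyl)-3-methyloxiran-2-yl]-6,10-dimethyldodeca-5,9-dien-2-one
Conditions: tBuPh2SiCl (1.2 equiv), imidazole (2.5 equiv), CH2Cl2, 0 °C to rt
Reagents that add atoms: tert-butyl(chloro)diphenylsilane, CC(C)(C)[Si](Cl)(c1ccccc1)c1ccccc1
Why: Imidazole-promoted silylation of the primary alcohol leaves the oxirane and the ketone untouched and installs a bulky, weakly Lewis-basic ether that cannot take part at C4 as an ester would and that will outlast the aqueous acid of step 6.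

Step 4
Reactants: 4 (5E,9E)-12-[(2R,3R)-3-({[tert-butyl(diphenyl)silyl]oxy}methyl)-3-methyloxiran-2-yl]-6,10-dimethyldodeca-5,9-dien-2-one
Product: 5 (3R,4S,5S,8S,9S,10R)-18-{[tert-butyl(diphenyl)silyl]oxy}-8,13-epoxy-14,15-dinorlabd-12-en-3-ol (trans-fused decalin with a trans-fused dihydropyran; 3-OH, C18 and the C8–O bond equatorial)
Conditions: BF3·OEt2 (0.5 equiv), CH2Cl2 (0.01 M), −78 °C; Et3N quench at −78 °C; chromatography on Et3N-deactivated silica
Reagents that add atoms: none
Why: Proposed new method: BF3 bound to the oxirane oxygen weakens the C4–O bond, C5 of the C5=C10 alkene attacks C4 from the back (ring A, 6-endo, both oxirane carbons in the ring), C9 of the C8=C9 alkene takes the C10 cation (ring B, 6-endo), the C13 carbonyl oxygen adds to the tertiary C8 cation (dihydropyran, six-membered, 6-endo with respect to C8=C9), and loss of a C12 proton returns the acid. The closest known reaction types are the Lewis-acid epoxy-polyene bicyclisation and the acid-induced, carbonyl-oxygen-terminated cyclisation of farnesylacetone to the sclareol oxide skeleton; only their union in one substrate is new. C3 keeps the configuration written by the Sharpless step and C4 is inverted, which places the (E)-CH2OSi group equatorial (C18) and the methyl axial (C19). Chair–chair folding of the all-(E) chain should give the trans ring fusion (C5–H anti to C10–CH3) and an equatorial C11 at C9, and anti addition of C10 and oxygen across the (E)-C8=C9 bond should give the equatorial C8–O bond with axial C17. The step needs the oxirane to be activated although the ketone is the stronger base, the cascade to run to the end without proton loss at C10 or C8, and the acid-labile enol ether to survive next to the new C3 hydroxyl; reversible ketone binding to a substoichiometric amount of BF3, three tertiary cations, the non-participating silyl ether, high dilution at −78 °C and the cold amine quench are meant to secure this. Should part of the oxocarbenium ion lose a C16 proton instead, the exocyclic enol ether converges on the same ketone in step 6.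

Step 5
Reactants: 5 (3R,4S,5S,8S,9S,10R)-18-{[tert-butyl(diphenyl)silyl]oxy}-8,13-epoxy-14,15-dinorlabd-12-en-3-ol
Product: 6 O-[(3R,4S,5S,8S,9S,10R)-18-{[tert-butyl(diphenyl)silyl]oxy}-8,13-epoxy-14,15-dinorlabd-12-en-3-yl] 1H-imidazole-1-carbothioate
Conditions: 1,1'-thiocarbonyldiimidazole (3 equiv), DMAP (0.3 equiv), toluene, 90 °C
Reagents that add atoms: 1,1'-thiocarbonyldiimidazole, S=C(n1ccnc1)n1ccnc1
Why: Thioacylation of the equatorial C3 hydroxyl by acyl transfer from the diimidazole gives the radical precursor under neutral conditions, so no alkoxide is formed that could trigger silyl migration from O18, and the acid-sensitive enol ether, which at this stage masks both the C13 ketone and the C8 hydroxyl, is preserved.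

Step 6
Reactants: 6 O-[(3R,4S,5S,8S,9S,10R)-18-{[tert-butyl(diphenyl)silyl]oxy}-8,13-epoxy-14,15-dinorlabd-12-en-3-yl] 1H-imidazole-1-carbothioate
Product: 8 (4S,5S,8S,9S,10R)-18-{[tert-butyl(diphenyl)silyl]oxy}-8-hydroxy-14,15-dinorlabdan-13-one, via deoxygenated enol ether 7 (not isolated)
Conditions: Bu3SnH (2 equiv), AIBN (0.2 equiv), toluene, 100 °C; then THF, 1 M aq. HCl, rt
Reagents that add atoms: water, O
Why: Barton–McCombie deoxygenation: the stannyl radical adds to sulfur, the C3–O bond breaks and the secondary C3 radical takes hydrogen from Bu3SnH without touching a stereocentre, after which dilute acid protonates C12 of the enol ether and water opens the oxocarbenium ion to the C13 methyl ketone, leaving the original oxygen on C8 with its configuration unchanged.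

Step 7
Reactants: 8 (4S,5S,8S,9S,10R)-18-{[tert-butyl(diphenyl)silyl]oxy}-8-hydroxy-14,15-dinorlabdan-13-one; 9 triethyl phosphonoacetate
Product: 10 ethyl (4S,5S,8S,9S,10R,13E)-18-{[tert-butyl(diphenyl)silyl]oxy}-8-hydroxylabd-13-en-15-oate
Conditions: 9 (3.0 equiv), NaH (2.8 equiv), THF, 0 °C, then 8, 60 °C; minor (13Z) isomer removed on silica
Reagents that add atoms: none
Why: Horner–Wadsworth–Emmons olefination: the stabilised phosphonate anion adds reversibly to the methyl ketone and elimination through the less crowded oxaphosphetane places the ester trans to the C12 chain (mainly 13E), while keeping NaH below the amount of phosphonate leaves the far less acidic C8 hydroxyl protonated so that it cannot add to the new enoate.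

Step 8
Reactants: 10 ethyl (4S,5S,8S,9S,10R,13E)-18-{[tert-butyl(diphenyl)silyl]oxy}-8-hydroxylabd-13-en-15-oate
Product: 11 (4S,5S,8S,9S,10R,13E)-18-{[tert-butyl(diphenyl)silyl]oxy}labd-13-ene-8,15-diol
Conditions: iBu2AlH (4 equiv), CH2Cl2, −78 to 0 °C; aq. Rochelle salt
Reagents that add atoms: none
Why: Hydride reduction of the conjugated ester with iBu2AlH proceeds by 1,2-addition only and should give the allylic alcohol with the (13E) geometry intact, the C8 hydroxyl merely consuming one equivalent of hydride and the silyl ether being inert.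

Step 9
Reactants: 11 (4S,5S,8S,9S,10R,13E)-18-{[tert-butyl(diphenyl)silyl]oxy}labd-13-ene-8,15-diol
Product: 12 (4S,5S,8S,9S,10R,13S)-18-{[tert-butyl(diphenyl)silyl]oxy}labdane-8,15-diol
Conditions: Ru(OAc)2[(R)-BINAP] (2 mol%), H2 (100 atm), MeOH, 25 °C
Reagents that add atoms: none
Why: Noyori asymmetric hydrogenation of an allylic alcohol: the C15 hydroxyl binds ruthenium and the (R)-BINAP ligand, which turns (E)-3-methylalk-2-en-1-ols of the geraniol type into the (S)-alcohols, should deliver hydrogen to the face of C13=C14 that gives 13S under catalyst control, the nearest ring stereocentre (C9) being three bonds away.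

Step 10
Reactants: 12 (4S,5S,8S,9S,10R,13S)-18-{[tert-butyl(diphenyl)silyl]oxy}labdane-8,15-diol; 13 Meldrum's acid (2,2-dimethyl-1,3-dioxane-4,6-dione)
Product: 14 3-{[(4S,5S,8S,9S,10R,13S)-18-{[tert-butyl(diphenyl)silyl]oxy}-8-hydroxylabdan-15-yl]oxy}-3-oxopropanoic acid
Conditions: 13 (1.3 equiv), toluene, 85 °C
Reagents that add atoms: none
Why: Acylation by ring opening of Meldrum's acid: the primary C15 hydroxyl attacks a ring carbonyl and loss of acetone leaves the malonic acid half ester directly, the tertiary C8 hydroxyl being too hindered to compete and the temperature staying below that at which the half ester loses CO2.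

Step 11
Reactants: 14 3-{[(4S,5S,8S,9S,10R,13S)-18-{[tert-butyl(diphenyl)silyl]oxy}-8-hydroxylabdan-15-yl]oxy}-3-oxopropanoic acid
Product: 15 3-{[(4S,5S,8S,9S,10R,13S)-8,18-dihydroxylabdan-15-yl]oxy}-3-oxopropanoic acid (CNP0324566.1)
Conditions: Bu4NF (4 equiv), AcOH (4 equiv), THF, rt to 40 °C; work-up at pH 3–4
Reagents that add atoms: none
Why: Fluoride-induced desilylation: formation of the Si–F bond frees the neopentyl C18 hydroxyl, and the acetic acid buffer keeps the medium near neutral so that the malonate ester is neither cleaved nor transferred and the tertiary alcohol does not eliminate.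

Compound list
1 | (5E,9E)-farnesylacetone, (5E,9E)-6,10,14-trimethylpentadeca-5,9,13-trien-2-one | CC(C)=CCC/C(C)=C/CC/C(C)=C/CCC(C)=O | starting material
2 | (5E,9E,13E)-15-hydroxy-6,10,14-trimethylpentadeca-5,9,13-trien-2-one | CC(=O)CC/C=C(\C)CC/C=C(\C)CC/C=C(\C)CO | intermediate
3 | (5E,9E)-12-[(2R,3R)-3-(hydroxymethyl)-3-methyloxiran-2-yl]-6,10-dimethyldodeca-5,9-dien-2-one | CC(=O)CC/C=C(\C)CC/C=C(\C)CC[C@H]1O[C@]1(C)CO | intermediate
4 | (5E,9E)-12-[(2R,3R)-3-({[tert-butyl(diphenyl)silyl]oxy}methyl)-3-methyloxiran-2-yl]-6,10-dimethyldodeca-5,9-dien-2-one | CC(=O)CC/C=C(\C)CC/C=C(\C)CC[C@H]1O[C@]1(C)CO[Si](c1ccccc1)(c1ccccc1)C(C)(C)C | intermediate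
5 | (3R,4S,5S,8S,9S,10R)-18-{[tert-butyl(diphenyl)silyl]oxy}-8,13-epoxy-14,15-dinorlabd-12-en-3-ol | CC1=CC[C@H]2[C@]3(C)CC[C@@H](O)[C@](C)(CO[Si](c4ccccc4)(c4ccccc4)C(C)(C)C)[C@H]3CC[C@]2(C)O1 | intermediate
6 | O-[(3R,4S,5S,8S,9S,10R)-18-{[tert-butyl(diphenyl)silyl]oxy}-8,13-epoxy-14,15-dinorlabd-12-en-3-yl] 1H-imidazole-1-carbothioate | CC1=CC[C@H]2[C@]3(C)CC[C@@H](OC(=S)n4ccnc4)[C@](C)(CO[Si](c4ccccc4)(c4ccccc4)C(C)(C)C)[C@H]3CC[C@]2(C)O1 | intermediate
7 | (4S,5S,8S,9S,10R)-18-{[tert-butyl(diphenyl)silyl]oxy}-8,13-epoxy-14,15-dinorlabd-12-ene | CC1=CC[C@H]2[C@]3(C)CCC[C@](C)(CO[Si](c4ccccc4)(c4ccccc4)C(C)(C)C)[C@H]3CC[C@]2(C)O1 | intermediate (not isolated)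
8 | (4S,5S,8S,9S,10R)-18-{[tert-butyl(diphenyl)silyl]oxy}-8-hydroxy-14,15-dinorlabdan-13-one | CC(=O)CC[C@H]1[C@]2(C)CCC[C@](C)(CO[Si](c3ccccc3)(c3ccccc3)C(C)(C)C)[C@H]2CC[C@]1(C)O | intermediate
9 | triethyl phosphonoacetate | CCOC(=O)CP(=O)(OCC)OCC | starting material
10 | ethyl (4S,5S,8S,9S,10R,13E)-18-{[tert-butyl(diphenyl)silyl]oxy}-8-hydroxylabd-13-en-15-oate | CCOC(=O)/C=C(\C)CC[C@H]1[C@]2(C)CCC[C@](C)(CO[Si](c3ccccc3)(c3ccccc3)C(C)(C)C)[C@H]2CC[C@]1(C)O | intermediate
11 | (4S,5S,8S,9S,10R,13E)-18-{[tert-butyl(diphenyl)silyl]oxy}labd-13-ene-8,15-diol | OC/C=C(\C)CC[C@H]1[C@]2(C)CCC[C@](C)(CO[Si](c3ccccc3)(c3ccccc3)C(C)(C)C)[C@H]2CC[C@]1(C)O | intermediate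
12 | (4S,5S,8S,9S,10R,13S)-18-{[tert-butyl(diphenyl)silyl]oxy}labdane-8,15-diol | C[C@H](CCO)CC[C@H]1[C@]2(C)CCC[C@](C)(CO[Si](c3ccccc3)(c3ccccc3)C(C)(C)C)[C@H]2CC[C@]1(C)O | intermediate
13 | Meldrum's acid, 2,2-dimethyl-1,3-dioxane-4,6-dione | CC1(C)OC(=O)CC(=O)O1 | starting material
14 | 3-{[(4S,5S,8S,9S,10R,13S)-18-{[tert-butyl(diphenyl)silyl]oxy}-8-hydroxylabdan-15-yl]oxy}-3-oxopropanoic acid | C[C@H](CCOC(=O)CC(=O)O)CC[C@H]1[C@]2(C)CCC[C@](C)(CO[Si](c3ccccc3)(c3ccccc3)C(C)(C)C)[C@H]2CC[C@]1(C)O | intermediate
15 | 3-{[(4S,5S,8S,9S,10R,13S)-8,18-dihydroxylabdan-15-yl]oxy}-3-oxopropanoic acid (CNP0324566.1) | C[C@H](CCOC(=O)CC(=O)O)CC[C@H]1[C@]2(C)CCC[C@](C)(CO)[C@H]2CC[C@]1(C)O | target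

Total step count: 11. Longest linear sequence: 11 steps, from 1 to 15 (9 and 13 are bought).

Steps most likely to fail

Step 4 (new method). The cascade may stop early through proton loss or fluoride capture at the C10 or C8 cation, the oxirane may rearrange by hydride shift before the alkene arrives, or the acid may add the new C3 hydroxyl of one molecule to the enol ether of another. The fallback uses known chemistry and replaces the cationic ring closure by a radical one. It sets out from 4: the oxirane is opened homolytically with Cp2TiCl (a trivalent titanium reagent made from Cp2TiCl2 and Mn dust, THF, rt), the tertiary C4 radical closes rings A and B by two 6-endo additions, and the C8 radical is turned by a second Cp2TiCl into the exocyclic alkene. This should give (3R,4S,5S,9R,10S)-18-{[tert-butyl(diphenyl)silyl]oxy}-3-hydroxy-14,15-dinorlabd-8(17)-en-13-one F1. The dialkyl ketone is not reduced by this reagent. The C4 configuration is no longer passed on from the oxirane but should follow from the preference of the large CH2OSi group for the equatorial position. Brief treatment of F1 with camphorsulfonic acid (cat.) in CH2Cl2 at 0 °C protonates the C8=C17 alkene, and the carbonyl oxygen closes the dihydropyran from the equatorial side, the known second half of the ketone-terminated cyclisation. The route is rejoined at 5.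

Step 1. Over-oxidation of the allylic alcohol to the enal, attack at internal allylic positions and attack next to the ketone may leave little 2. The fallback sets out from 1 and masks the ketone first (ethylene glycol, TsOH cat., benzene, reflux with removal of water) as 2-methyl-2-[(3E,7E)-4,8,12-trimethyltrideca-3,7,11-trien-1-yl]-1,3-dioxolane F2. The SeO2/tBuOOH oxidation is then pushed to higher conversion and the crude alcohol/enal mixture is reduced with NaBH4 in MeOH at 0 °C, which is possible only because no ketone is present. This should give (2E,6E,10E)-2,6,10-trimethyl-13-(2-methyl-1,3-dioxolan-2-yl)trideca-2,6,10-trien-1-ol F3. Pyridinium p-toluenesulfonate in aqueous acetone removes the ketal and the route is rejoined at 2.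

Step 7. The methyl group and the C12 chain differ little in size, so the olefination may show poor E/Z selectivity and much material would be lost as the wrong geometric isomer. The fallback uses both isomers stereoconvergently and sets out from 8. The olefination mixture of 10 and ethyl (4S,5S,8S,9S,10R,13Z)-18-{[tert-butyl(diphenyl)silyl]oxy}-8-hydroxylabd-13-en-15-oate F4 is reduced together with iBu2AlH. The allylic alcohols 11 and (4S,5S,8S,9S,10R,13Z)-18-{[tert-butyl(diphenyl)silyl]oxy}labd-13-ene-8,15-diol F5 are separated on silica. F5 is then hydrogenated with the enantiomeric catalyst Ru(OAc)2[(S)-BINAP]; because (E)- and (Z)-allylic alcohols give opposite configurations with one ligand, the Z stream with the (S) ligand should also give 13S. Both streams meet at 12.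

Further compounds
F1 | step 4 | (3R,4S,5S,9R,10S)-18-{[tert-butyl(diphenyl)silyl]oxy}-3-hydroxy-14,15-dinorlabd-8(17)-en-13-one | CC(=O)CC[C@H]1[C@]2(C)CC[C@@H](O)[C@](C)(CO[Si](c3ccccc3)(c3ccccc3)C(C)(C)C)[C@H]2CCC1=C
F2 | step 1 | 2-methyl-2-[(3E,7E)-4,8,12-trimethyltrideca-3,7,11-trien-1-yl]-1,3-dioxolane | CC(C)=CCC/C(C)=C/CC/C(C)=C/CCC1(C)OCCO1
F3 | step 1 | (2E,6E,10E)-2,6,10-trimethyl-13-(2-methyl-1,3-dioxolan-2-yl)trideca-2,6,10-trien-1-ol | CC1(CC/C=C(\C)CC/C=C(\C)CC/C=C(\C)CO)OCCO1
F4 | step 7 | ethyl (4S,5S,8S,9S,10R,13Z)-18-{[tert-butyl(diphenyl)silyl]oxy}-8-hydroxylabd-13-en-15-oate | CCOC(=O)/C=C(/C)CC[C@H]1[C@]2(C)CCC[C@](C)(CO[Si](c3ccccc3)(c3ccccc3)C(C)(C)C)[C@H]2CC[C@]1(C)O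
F5 | step 7 | (4S,5S,8S,9S,10R,13Z)-18-{[tert-butyl(diphenyl)silyl]oxy}labd-13-ene-8,15-diol | OC/C=C(/C)CC[C@H]1[C@]2(C)CCC[C@](C)(CO[Si](c3ccccc3)(c3ccccc3)C(C)(C)C)[C@H]2CC[C@]1(C)O
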